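The γ-lactone (phthalide) ring fused to ring B is closed by joining its CH2 carbon to the neighbouring arene carbon. That arene carbon is the only ring-B carbon left unsubstituted, and it lies between the carboxyl-bearing carbon and the phenolic oxygen that later becomes the diaryl ether. The precursor is an ortho-iodo benzoate whose ester oxygen already carries the CH2 as a (tributylstannyl)methyl group; an intramolecular Stille coupling forms the C–C bond and releases the phthalide phenol. SNAr on a 2-fluoroisophthalate (ring A), debenzylation, lactonisation to the seven-membered depsidone ring, acidolysis and a final aldehyde reduction complete the synthesis.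

Key step: step 8

Remark: the target has no stereocentre; sesamol, 3-fluoro-5-methylphenol, tributyl(iodomethyl)stannane and sodium benzyloxide (1 M in benzyl alcohol) are taken as purchasable.

Step 1
Reactants: 1 sesamol (1,3-benzodioxol-5-ol)
Product: 2 6-hydroxy-1,3-benzodioxole-5-carboxylic acid
Conditions: K2CO3, CO2 (50 bar), 175 °C; then aq HCl
Reagents that add atoms: carbon dioxide, O=C=O
Why: Kolbe–Schmitt carboxylation of the potassium phenoxide should go to the less hindered ortho carbon, which is also para to a dioxole oxygen.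

Step 2
Reactants: 2 6-hydroxy-1,3-benzodioxole-5-carboxylic acid
Product: 3 7-formyl-6-hydroxy-1,3-benzodioxole-5-carboxylic acid
Conditions: hexamethylenetetramine, TFA, 80 °C; then 2 M HCl, 60 °C
Reagents that add atoms: hexamethylenetetramine, C1N2CN3CN1CN(C2)C3; water, O
Why: Duff formylation should attack the only free position ortho to the phenol (the para position is blocked), the carbon between OH and the dioxole oxygen, and acid hydrolysis of the iminium releases the aldehyde.

Step 3
Reactants: 3 7-formyl-6-hydroxy-1,3-benzodioxole-5-carboxylic acid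
Product: 4 benzyl 6-(benzyloxy)-7-formyl-1,3-benzodioxole-5-carboxylate
Conditions: BnBr (2.5 equiv), K2CO3, DMF, 60 °C
Reagents that add atoms: benzyl bromide, BrCc1ccccc1
Why: Williamson-type O-alkylation should convert the carboxylic acid and the chelated phenol into benzyl ester and benzyl ether in one operation.

Step 4
Reactants: 4 benzyl 6-(benzyloxy)-7-formyl-1,3-benzodioxole-5-carboxylate
Product: 5 benzyl 2,4-bis(benzyloxy)-3-formyl-5-hydroxybenzoate
Conditions: NaOCH2Ph (1 M in BnOH, 3 equiv), DMSO, 70 °C; then aq HCl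
Reagents that add atoms: sodium benzyloxide, [Na+].[O-]Cc1ccccc1
Why: nucleophilic aromatic substitution (addition–elimination cleavage of the methylenedioxy ring) by benzyloxide should occur at the dioxole carbon para to the ester and ortho to the formyl group, the expelled aryloxymethoxide loses formaldehyde to leave the other oxygen as the free phenol, and exchange at the benzyl ester or the activated benzyl ether is degenerate.

Step 5
Reactants: 5 benzyl 2,4-bis(benzyloxy)-3-formyl-5-hydroxybenzoate
Product: 6 2,4-bis(benzyloxy)-3-formyl-5-hydroxybenzoic acid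
Conditions: LiOH·H2O, THF/H2O, 45 °C; then aq HCl
Reagents that add atoms: lithium hydroxide, [Li+].[OH-]
Why: saponification of the benzyl ester, which has one free ortho position, should proceed while benzyl ethers, the non-enolisable aldehyde and the phenol tolerate aqueous base.

Step 6
Reactants: 6 2,4-bis(benzyloxy)-3-formyl-5-hydroxybenzoic acid
Product: 7 2,4-bis(benzyloxy)-3-formyl-5-hydroxy-6-iodobenzoic acid
Conditions: NIS, MeCN, 0 °C to rt
Reagents that add atoms: N-iodosuccinimide, O=C1CCC(=O)N1I
Why: electrophilic aromatic iodination should occur ortho to the free phenol, at the only unsubstituted ring carbon.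

Step 7
Reactants: 7 2,4-bis(benzyloxy)-3-formyl-5-hydroxy-6-iodobenzoic acid
Product: 8 (tributylstannyl)methyl 2,4-bis(benzyloxy)-3-formyl-5-hydroxy-6-iodobenzoate
Conditions: KHCO3 (1.05 equiv), Bu3SnCH2I, DMF, rt
Reagents that add atoms: tributyl(iodomethyl)stannane, CCCC[Sn](CCCC)(CCCC)CI
Why: SN2 O-alkylation of the potassium carboxylate by the primary iodide should give the acyloxymethylstannane, since hydrogencarbonate deprotonates the acid but leaves the phenol protonated.

Step 8
Reactants: 8 (tributylstannyl)methyl 2,4-bis(benzyloxy)-3-formyl-5-hydroxy-6-iodobenzoate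
Product: 9 5,7-bis(benzyloxy)-4-hydroxy-1-oxo-1,3-dihydro-2-benzofuran-6-carbaldehyde
Conditions: Pd(PPh3)4 (10 mol %), CuI (20 mol %), CsF (2.2 equiv), DMF (0.01 M), 60 °C
Reagents that add atoms: none
Why: Intramolecular Stille coupling: zerovalent palladium inserts into the aryl–iodine bond (helped by the para formyl group), the acyloxymethyl group passes from fluoride-activated tin through copper to divalent palladium, and reductive elimination forms the aryl–CH2 bond. The closest known reactions are Stille couplings of hydroxymethyl-, alkoxymethyl- and acyloxymethyl-stannanes with aryl halides and palladium-catalysed lactone-forming couplings through an ester tether. The five-membered lactone is closed by C(sp2)–C(sp3) reductive elimination from a six-membered oxa-palladacycle, and no stereocentre is formed. The step needs transfer of the oxygen-bearing CH2 rather than butyl, which the α-oxygen and the intramolecular setting favour, and ring closure rather than oligomerisation, which dilution secures. The site is fixed by the iodine, which step 6 could place only on the single free carbon next to the phenol. Benzyl ethers, aldehyde and the caesium phenoxide should be tolerated.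

Step 9
Reactants: 10 3-fluoro-5-methylphenol
Product: 11 4-bromo-3-fluoro-5-methylphenol
Conditions: NBS, MeCN, 0 °C
Reagents that add atoms: N-bromosuccinimide, O=C1CCC(=O)N1Br
Why: electrophilic bromination of the phenol with NBS in acetonitrile should go para to OH, the position flanked by F and CH3.

Step 10
Reactants: 11 4-bromo-3-fluoro-5-methylphenol
Product: 12 2-bromo-1-fluoro-5-(methoxymethoxy)-3-methylbenzene
Conditions: MOMCl, iPr2NEt, CH2Cl2, 0 °C to rt
Reagents that add atoms: chloromethyl methyl ether, COCCl
Why: O-alkylation should give the MOM ether, an acid-labile protecting group that also directs the next metalation.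

Step 11
Reactants: 12 2-bromo-1-fluoro-5-(methoxymethoxy)-3-methylbenzene
Product: 14 tert-butyl 3-bromo-2-fluoro-6-(methoxymethoxy)-4-methylbenzoate, via aryllithium 13 (not isolated)
Conditions: LiN(iPr)2, THF, −78 °C; then Boc2O, −78 °C to rt
Reagents that add atoms: di-tert-butyl dicarbonate, CC(C)(C)OC(=O)OC(=O)OC(C)(C)C
Why: directed ortho-metalation should remove the proton flanked by F and OMOM (the amide base does not exchange bromine and no hydrogen lies ortho to Br), and acylation of the aryllithium with Boc2O gives the tert-butyl ester.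

Step 12
Reactants: 14 tert-butyl 3-bromo-2-fluoro-6-(methoxymethoxy)-4-methylbenzoate
Product: 16 1-benzyl 3-tert-butyl 2-fluoro-4-(methoxymethoxy)-6-methylbenzene-1,3-dicarboxylate, via arylmagnesium chloride 15 (not isolated)
Conditions: iPrMgCl·LiCl, THF, −15 to 0 °C; then ClCO2Bn, −20 °C to rt
Reagents that add atoms: benzyl chloroformate, O=C(Cl)OCc1ccccc1
Why: bromine–magnesium exchange (Knochel turbo-Grignard), favoured by the ortho fluorine and tolerated by the hindered tert-butyl ester, followed by acylation with the chloroformate should give the mixed diester.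

Step 13
Reactants: 9 5,7-bis(benzyloxy)-4-hydroxy-1-oxo-1,3-dihydro-2-benzofuran-6-carbaldehyde; 16 1-benzyl 3-tert-butyl 2-fluoro-4-(methoxymethoxy)-6-methylbenzene-1,3-dicarboxylate
Product: 17 1-benzyl 3-tert-butyl 2-{[5,7-bis(benzyloxy)-6-formyl-1-oxo-1,3-dihydro-2-benzofuran-4-yl]oxy}-4-(methoxymethoxy)-6-methylbenzene-1,3-dicarboxylate
Conditions: Cs2CO3, DMSO, 90 °C
Reagents that add atoms: none
Why: SNAr (addition–elimination through a Meisenheimer adduct) of the caesium phenoxide should take place on the fluorine-bearing carbon, which is activated by two ortho ester carbonyls and carries the only leaving group.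

Step 14
Reactants: 17 the diaryl ether of step 13
Product: 18 3-(tert-butoxycarbonyl)-2-[(6-formyl-5,7-dihydroxy-1-oxo-1,3-dihydro-2-benzofuran-4-yl)oxy]-4-(methoxymethoxy)-6-methylbenzoic acid
Conditions: H2 (1 atm), 10% Pd/C, EtOAc, rt
Reagents that add atoms: none
Why: hydrogenolysis should cleave the benzyl ester and both benzyl ethers in one step while tert-butyl ester, MOM ether, lactone and, with control of hydrogen uptake, the chelated aryl aldehyde are kept.

Step 15
Reactants: 18 the seco acid of step 14
Product: 19 protected depsidone (the target skeleton with CHO in place of CH2OH, CO2tBu in place of CO2H and OMOM in place of the ring-A OH)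
Conditions: EDC·HCl, DMAP, CH2Cl2 (0.005 M), rt
Reagents that add atoms: none
Why: carbodiimide/DMAP lactonisation (Steglich-type esterification) at high dilution should close the seven-membered depsidone ring, because only the phenol ortho to the diaryl ether oxygen can reach the acid while the other phenol is para to the ether link and hydrogen-bonded to two carbonyls.

Step 16
Reactants: 19 protected depsidone
Product: 20 formyl depsidone acid (the target with CHO in place of CH2OH)
Conditions: TFA/CH2Cl2 (1:1), H2O (2%), rt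
Reagents that add atoms: none
Why: acidolysis should remove the tert-butyl ester and the MOM ether together, while aryl ester, lactone, diaryl ether and aldehyde are stable to acid.

Step 17
Reactants: 20 formyl depsidone acid
Product: 21 conneotricone
Conditions: NaBH(OAc)3, THF/AcOH, 0 °C to rt
Reagents that add atoms: none
Why: chemoselective hydride reduction of the aldehyde, assisted by the neighbouring phenol, should leave the depsidone ester, the γ-lactone and the carboxylic acid untouched, and it comes last so that the acid-sensitive ortho-hydroxybenzyl alcohol never meets strong acid or hydrogenolysis.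

Compound list
1 | sesamol (1,3-benzodioxol-5-ol) | Oc1ccc2OCOc2c1 | starting material
2 | 6-hydroxy-1,3-benzodioxole-5-carboxylic acid | O=C(O)c1cc2OCOc2cc1O | intermediate
3 | 7-formyl-6-hydroxy-1,3-benzodioxole-5-carboxylic acid | O=Cc1c(O)c(C(=O)O)cc2OCOc12 | intermediate
4 | benzyl 6-(benzyloxy)-7-formyl-1,3-benzodioxole-5-carboxylate | O=Cc1c(OCc2ccccc2)c(C(=O)OCc3ccccc3)cc4OCOc14 | intermediate
5 | benzyl 2,4-bis(benzyloxy)-3-formyl-5-hydroxybenzoate | O=Cc1c(OCc2ccccc2)c(C(=O)OCc3ccccc3)cc(O)c1OCc4ccccc4 | intermediate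
6 | 2,4-bis(benzyloxy)-3-formyl-5-hydroxybenzoic acid | O=Cc1c(OCc2ccccc2)c(C(=O)O)cc(O)c1OCc3ccccc3 | intermediate
7 | 2,4-bis(benzyloxy)-3-formyl-5-hydroxy-6-iodobenzoic acid | O=Cc1c(OCc2ccccc2)c(C(=O)O)c(I)c(O)c1OCc3ccccc3 | intermediate
8 | (tributylstannyl)methyl 2,4-bis(benzyloxy)-3-formyl-5-hydroxy-6-iodobenzoate | CCCC[Sn](CCCC)(CCCC)COC(=O)c1c(I)c(O)c(OCc2ccccc2)c(C=O)c1OCc3ccccc3 | intermediate
9 | 5,7-bis(benzyloxy)-4-hydroxy-1-oxo-1,3-dihydro-2-benzofuran-6-carbaldehyde | O=Cc1c(OCc2ccccc2)c(O)c3COC(=O)c3c1OCc4ccccc4 | intermediate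
10 | 3-fluoro-5-methylphenol | Cc1cc(O)cc(F)c1 | starting material
11 | 4-bromo-3-fluoro-5-methylphenol | Cc1cc(O)cc(F)c1Br | intermediate
12 | 2-bromo-1-fluoro-5-(methoxymethoxy)-3-methylbenzene | COCOc1cc(C)c(Br)c(F)c1 | intermediate
13 | [3-bromo-2-fluoro-6-(methoxymethoxy)-4-methylphenyl]lithium, formed in the flask | [Li]c1c(F)c(Br)c(C)cc1OCOC | intermediate
14 | tert-butyl 3-bromo-2-fluoro-6-(methoxymethoxy)-4-methylbenzoate | COCOc1cc(C)c(Br)c(F)c1C(=O)OC(C)(C)C | intermediate
15 | [3-(tert-butoxycarbonyl)-2-fluoro-4-(methoxymethoxy)-6-methylphenyl]magnesium chloride, formed in the flask | Cl[Mg]c1c(C)cc(OCOC)c(C(=O)OC(C)(C)C)c1F | intermediate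
16 | 1-benzyl 3-tert-butyl 2-fluoro-4-(methoxymethoxy)-6-methylbenzene-1,3-dicarboxylate | COCOc1cc(C)c(C(=O)OCc2ccccc2)c(F)c1C(=O)OC(C)(C)C | intermediate
17 | 1-benzyl 3-tert-butyl 2-{[5,7-bis(benzyloxy)-6-formyl-1-oxo-1,3-dihydro-2-benzofuran-4-yl]oxy}-4-(methoxymethoxy)-6-methylbenzene-1,3-dicarboxylate | COCOc1cc(C)c(C(=O)OCc2ccccc2)c(Oc3c(OCc4ccccc4)c(C=O)c(OCc5ccccc5)c6C(=O)OCc36)c1C(=O)OC(C)(C)C | intermediate
18 | 3-(tert-butoxycarbonyl)-2-[(6-formyl-5,7-dihydroxy-1-oxo-1,3-dihydro-2-benzofuran-4-yl)oxy]-4-(methoxymethoxy)-6-methylbenzoic acid | COCOc1cc(C)c(C(=O)O)c(Oc2c(O)c(C=O)c(O)c3C(=O)OCc23)c1C(=O)OC(C)(C)C | intermediate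
19 | protected depsidone: tert-butyl ester and MOM ether of the formyl depsidone acid 20 | Cc1cc(OCOC)c(C(=O)OC(C)(C)C)c2c1C(=O)Oc1c(C=O)c(O)c3c(c1O2)COC3=O | intermediate
20 | formyl depsidone acid (target with CHO in place of CH2OH) | Cc1cc(O)c(C(=O)O)c2c1C(=O)Oc1c(C=O)c(O)c3c(c1O2)COC3=O | intermediate
21 | conneotricone | Cc1cc(O)c(C(=O)O)c2c1C(=O)Oc1c(CO)c(O)c3c(c1O2)COC3=O | target

Total step count: 17. Longest linear sequence: 13 steps (steps 1–8 and 13–17, from sesamol).

Steps most likely to fail

Step 13. The substitution may stall because both esters flanking the fluorine are twisted out of conjugation and both partners are di-ortho-substituted. The fallback changes the electrophile to one activated by a coplanar ortho-formyl group. Setting out from 14, bromine–magnesium exchange (iPrMgCl·LiCl) and quench with DMF would give tert-butyl 2-fluoro-3-formyl-6-(methoxymethoxy)-4-methylbenzoate F1. Setting out from 9, acetalisation with 2,2-dimethylpropane-1,3-diol (TsOH, toluene, water removal) would mask the ring-B aldehyde as 5,7-bis(benzyloxy)-6-(5,5-dimethyl-1,3-dioxan-2-yl)-4-hydroxy-2-benzofuran-1(3H)-one F2, so that the two formyl groups stay distinguishable. SNAr of F2 on F1 (Cs2CO3, DMF, 70 °C) would give tert-butyl 2-{[5,7-bis(benzyloxy)-6-(5,5-dimethyl-1,3-dioxan-2-yl)-1-oxo-1,3-dihydro-2-benzofuran-4-yl]oxy}-3-formyl-6-(methoxymethoxy)-4-methylbenzoate F3. Pinnick oxidation (NaClO2, NaH2PO4, 2-methyl-2-butene) would give the corresponding benzoic acid F4, and hydrogenolysis (H2, Pd/C) would give 3-(tert-butoxycarbonyl)-2-{[6-(5,5-dimethyl-1,3-dioxan-2-yl)-5,7-dihydroxy-1-oxo-1,3-dihydro-2-benzofuran-4-yl]oxy}-4-(methoxymethoxy)-6-methylbenzoic acid F5. Mild acetal hydrolysis (pyridinium tosylate, wet acetone) would then come back to the route at 18.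

Step 8. Ring closure may be lost to protodestannylation, or the tin-to-palladium transfer may be too slow because the ester must reach its less stable s-cis rotamer. The fallback makes the two bonds of the lactone in the reverse order. Setting out from 7, intermolecular Stille hydroxymethylation with (tributylstannyl)methanol (Pd(PPh3)4, dioxane, 90 °C) would give 2,4-bis(benzyloxy)-3-formyl-5-hydroxy-6-(hydroxymethyl)benzoic acid F6. This hydroxy acid should lactonise on acidic work-up (TsOH, toluene) and so come back to the route at 9.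

Step 4. The alkoxide may consume the aldehyde by hydride transfer or Cannizzaro/Tishchenko-type redox faster than it opens the dioxole ring. The fallback masks the formyl group first. Setting out from 4, HC(OMe)3 and TsOH in MeOH would give benzyl 6-(benzyloxy)-7-(dimethoxymethyl)-1,3-benzodioxole-5-carboxylate F7. Ring cleavage with NaOCH2Ph in DMSO (110 °C), now driven by the para ester alone, would give benzyl 2,4-bis(benzyloxy)-3-(dimethoxymethyl)-5-hydroxybenzoate F8. Aqueous HCl in THF would unmask the aldehyde and come back to the route at 5.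

Further compounds
F1 | step 13 | tert-butyl 2-fluoro-3-formyl-6-(methoxymethoxy)-4-methylbenzoate | COCOc1cc(C)c(C=O)c(F)c1C(=O)OC(C)(C)C
F2 | step 13 | 5,7-bis(benzyloxy)-6-(5,5-dimethyl-1,3-dioxan-2-yl)-4-hydroxy-2-benzofuran-1(3H)-one | CC1(C)COC(OC1)c2c(OCc3ccccc3)c(O)c4COC(=O)c4c2OCc5ccccc5
F3 | step 13 | tert-butyl 2-{[5,7-bis(benzyloxy)-6-(5,5-dimethyl-1,3-dioxan-2-yl)-1-oxo-1,3-dihydro-2-benzofuran-4-yl]oxy}-3-formyl-6-(methoxymethoxy)-4-methylbenzoate | COCOc1cc(C)c(C=O)c(Oc2c(OCc3ccccc3)c(C4OCC(C)(C)CO4)c(OCc5ccccc5)c6C(=O)OCc26)c1C(=O)OC(C)(C)C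
F4 | step 13 | 2-{[5,7-bis(benzyloxy)-6-(5,5-dimethyl-1,3-dioxan-2-yl)-1-oxo-1,3-dihydro-2-benzofuran-4-yl]oxy}-3-(tert-butoxycarbonyl)-4-(methoxymethoxy)-6-methylbenzoic acid | COCOc1cc(C)c(C(=O)O)c(Oc2c(OCc3ccccc3)c(C4OCC(C)(C)CO4)c(OCc5ccccc5)c6C(=O)OCc26)c1C(=O)OC(C)(C)C
F5 | step 13 | 3-(tert-butoxycarbonyl)-2-{[6-(5,5-dimethyl-1,3-dioxan-2-yl)-5,7-dihydroxy-1-oxo-1,3-dihydro-2-benzofuran-4-yl]oxy}-4-(methoxymethoxy)-6-methylbenzoic acid | COCOc1cc(C)c(C(=O)O)c(Oc2c(O)c(C3OCC(C)(C)CO3)c(O)c4C(=O)OCc24)c1C(=O)OC(C)(C)C
F6 | step 8 | 2,4-bis(benzyloxy)-3-formyl-5-hydroxy-6-(hydroxymethyl)benzoic acid | O=Cc1c(OCc2ccccc2)c(C(=O)O)c(CO)c(O)c1OCc3ccccc3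
F7 | step 4 | benzyl 6-(benzyloxy)-7-(dimethoxymethyl)-1,3-benzodioxole-5-carboxylate | COC(OC)c1c(OCc2ccccc2)c(C(=O)OCc3ccccc3)cc4OCOc14
F8 | step 4 | benzyl 2,4-bis(benzyloxy)-3-(dimethoxymethyl)-5-hydroxybenzoate | COC(OC)c1c(OCc2ccccc2)c(C(=O)OCc3ccccc3)cc(O)c1OCc4ccccc4
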